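The ash run lost about twice as much L as it made Z by 15.0 min, and the birch run about twice by 4.00 min, so I read each Z as taking one L to form and holding a second.

| flask | L | X | temperature | remark | time |
|---|---|---|---|---|---|
| ash | 0.028 M | 0.021 M | 5 °C | run made earlier |  |
| birch | 0.044 M | 0.021 M | 38 °C | run made earlier |  |
| spring | 0.020 M | 0.0210 M | 30 °C |  | 4.0 min |
| summer | 0.020 M | 0.0210 M | −10 °C |  | 4.0 min |
| midnight | 0.020 M | 0.0210 M | 10 °C |  | 4.0 min |
| noon | 0.020 M | 0.0210 M | 50 °C |  | 4.0 min |

| run | time / min | Z / % | L / % |
|---|---|---|---|
| ash | 1.00 | 0.9 | 98.5 |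
| ash | 1.50 | 0.8 | 97.4 |
| ash | 2.50 | 1.9 | 95.6 |
| ash | 3.00 | 2.1 | 94.9 |
| ash | 5.00 | 3.7 | 92.5 |
| ash | 8.00 | 5.0 | 89.1 |
| ash | 15.0 | 9.4 | 80.7 |
| birch | 0.200 | 2.0 | 96.2 |
| birch | 0.667 | 6.9 | 88.2 |
| birch | 1.00 | 8.3 | 83.7 |
| birch | 1.50 | 10.4 | 78.1 |
| birch | 2.50 | 14.4 | 70.6 |
| birch | 3.00 | 15.5 | 68.4 |
| birch | 4.00 | 18.0 | 64.1 |

(readings scatter by 0.3 percentage points)

- what was read earlier has a scatter of 0.3 percentage points, one standard deviation
- a reading or a percentage of Z counts all its forms, free or not
- a reading of L is of its free form alone

- the best flask by amount of Z, in percent of the L charged; "all alike" if 1.5 percentage points covers them all (spring / summer / midnight / noon / all alike)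
- amount of Z at the end, in percent of the L charged, spring
- amount of Z at the end, in percent of the L charged, summer
- amount of Z at the end, in percent of the L charged, midnight
- amount of Z at the end, in percent of the L charged, noon

I replaced each curve by its mean, and took X, which was never read, as falling by one per Z. Over the whole ash run, Z gained per minute divided by mean free L times mean X read 0.352 /M/min; this is my mean-amounts constant, an apparent second-order rate constant.

Two stretches of one run give two readings of it, sharing the reading at their join. In the ash run the stretch up to 5.00 min read 0.375 /M/min and the stretch after it 0.343 /M/min, close enough for a Z of 3.7% read with a scatter of 0.3 percentage points, so I trusted the ash value. In the birch run the two parted: the stretch up to 1.00 min read 4.71 /M/min, but the later stretch read 2.88 /M/min. Z and L were read in both, so the assumed X was the suspect. To keep the early constant, the later birch stretch needs a mean X of 0.00928 M, less than the 0.0152 M that one per Z leaves. So I took the later stretch as the one that cheats, and kept the early constant.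

The ash and birch constants gave an apparent activation energy of 56.6 kJ/mol. That put the constant at 2.65 /M/min for spring, 0.0874 /M/min for summer, 0.543 /M/min for midnight and 10.6 /M/min for noon. Solving for the Z that agrees with its own means gave me 17.0%, 0.727%, 4.27% and 41.7% in that order. I distrusted the noon figure, since it leans on the one-per-Z X that the later birch stretch had put in doubt.

The forecast gave 10% for spring, 0.9% for summer, 3.5% for midnight and 22% for noon, below my spring and noon figures, and held that “Noon should be best”.

The flasks gave 15.5% in spring, 0.709% in summer, 4.28% at midnight and 23.3% at noon, the most.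

    L + Z ⇌ D, settled at all times (K = 870 /M, ΔH = 1.00 kJ/mol)
    L + X → Z (k = 0.196 /M/s, Ea = 58.0 kJ/mol)
    X → Q (k = 0.00938 /s, Ea = 85.0 kJ/mol)
    L + 2 X → G (k = 0.547 /M²/s, Ea = 37.0 kJ/mol)
    (constants at 50 °C)

Noon fell short of my 41.7%, and the noon flask ended with 5.52% of its X, where one X per Z would leave 77.8%. I carried the ash constant 0.352 /M/min and the activation energy to a repeat of summer at 15 °C. There the constant came to 0.823 /M/min and the means gave 6.29%. That flask gave 6.27%, with 88% of its X left.

(The readings were computed with made-up constants.)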